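**Plan**
1. The SMILES encodes the 2,3-cis isomer, (2S,3R), with H-2 and H-3 on the same face of dihydrofuran ring B (O1, C2, C3, C3a, C7a). Ring A is the benzo ring, ring C the 4-hydroxyphenyl on C2, ring D the 3,5-dihydroxyphenyl on C3, and ring E the 4-hydroxyphenyl at the end of the C4 ethyl chain.
2. Cuts, in retrosynthetic order: five O–benzyl bonds; the C2–H and C3–H bonds (back to the flat benzofuran, a temporary higher oxidation level); the C4–CH2 bond; then O1–C7a and C3–C3a together.
3. Enabling feature: O1–C2–C3 with rings C and D is the O–C=C of a deoxybenzoin enolate, a C,O-dinucleophile with C3 as the natural nucleophile. C7a–C3a–C4 are three neighbouring ring A carbons that map onto the Br–C, I–C, Br–C pattern of a symmetric 2-iodo-1,3-dibromoarene.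
4. Forward: the deoxybenzoin and the trihalide take two steps each. One palladium domino then fuses ring B onto ring A, and the bromide left at C4 takes the ring E chain by B-alkyl Suzuki–Miyaura coupling.
5. Stereochemistry: both centres come from one catalyst-controlled syn hydrogenation of C2=C3 (cis by mechanism, absolute sense from a chiral ruthenium NHC catalyst). Only neutral conditions follow, because the cis isomer is the less stable epimer and C2–O1 ionises easily.

Key step: step 5

Assumption: the sense of induction of the hydrogenation catalyst cannot be derived for this new substrate class. The enantiomer of the ligand that delivers the (2S,3R) series is fixed in a trial run, and the route is written for it.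

Step 1
Reactants: 1 5-bromoresorcinol (5-bromobenzene-1,3-diol)
Product: 2 1,3-bis(benzyloxy)-5-bromobenzene
Conditions: BnBr (2.2 equiv), K2CO3, DMF, rt to 60 °C
Reagents that add atoms: benzyl bromide, BrCc1ccccc1
Why: Williamson ether synthesis, in which both phenoxides of 1 displace bromide from benzyl bromide; benzyl is chosen because it withstands every basic palladium step and leaves at the end under neutral conditions.

Step 2
Reactants: 2 1,3-bis(benzyloxy)-5-bromobenzene; 3 4'-(benzyloxy)acetophenone
Product: 4 1-[4-(benzyloxy)phenyl]-2-[3,5-bis(benzyloxy)phenyl]ethan-1-one (the deoxybenzoin)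
Conditions: Pd2(dba)3 (1 mol %), rac-BINAP (2.4 mol %), NaOtBu, THF, 70 °C
Reagents that add atoms: none
Why: Palladium-catalysed ketone α-arylation, in which the sodium enolate of methyl ketone 3 couples with aryl bromide 2 through an arylpalladium enolate, and the chelating ligand together with the lower reactivity of the more stabilised, more hindered product enolate should hold the reaction at monoarylation.

Step 3
Reactants: 5 4-(benzyloxy)aniline
Product: 6 4-(benzyloxy)-2,6-dibromoaniline
Conditions: NBS (2.05 equiv), MeCN, 0 °C to rt, dark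
Reagents that add atoms: N-bromosuccinimide, O=C1CCC(=O)N1Br
Why: Electrophilic aromatic bromination, in which the amino group outweighs the ether as director and its para position is blocked, so both bromines should enter ortho to nitrogen and give the symmetric pattern.

Step 4
Reactants: 6 4-(benzyloxy)-2,6-dibromoaniline
Product: 8 5-(benzyloxy)-1,3-dibromo-2-iodobenzene, via arenediazonium tosylate 7 (not isolated)
Conditions: p-TsOH·H2O (3 equiv), NaNO2 (2 equiv), KI (2.5 equiv), MeCN/H2O, 10 °C to rt
Reagents that add atoms: potassium iodide, [K+].[I-]; sodium nitrite, [Na+].[O-]N=O, and p-toluenesulfonic acid, Cc1ccc(S(=O)(=O)O)cc1 (the atoms of these two stand only in 7)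
Why: Sandmeyer-type iododediazoniation, in which the weakly basic aniline is diazotised to a stable diazonium tosylate that iodide reduces and captures without copper, while the benzyl ether is inert to the cold dilute acid.

Step 5
Reactants: 4 1-[4-(benzyloxy)phenyl]-2-[3,5-bis(benzyloxy)phenyl]ethan-1-one; 8 5-(benzyloxy)-1,3-dibromo-2-iodobenzene (1.2 equiv)
Product: 10 6-(benzyloxy)-2-[4-(benzyloxy)phenyl]-3-[3,5-bis(benzyloxy)phenyl]-4-bromo-1-benzofuran, via alpha-arylated ketone 9 (not isolated)
Conditions: Pd(OAc)2 (5 mol %), PPh3 (20 mol %), Cs2CO3 (3 equiv), o-xylene, 140 °C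
Reagents that add atoms: none
Why: Zerovalent palladium inserts into the C–I bond of 8 much faster than into C–Br, the caesium enolate of 4 binds through carbon and reductive elimination forms C3–C3a to give 9; the more acidic 9 is deprotonated at once, palladium inserts into one of the two C–Br bonds beside the new substituent, the enolate oxygen replaces bromide on palladium and C–O reductive elimination forms O1–C7a. The closest known reaction type is the palladium-catalysed domino C-arylation/O-arylation of benzyl aryl ketones with 1,2-dihalobenzenes to 2,3-diarylbenzofurans, with a copper-catalysed relative that joins 1-bromo-2-iodobenzenes and β-keto esters. Ring B closes by reductive elimination from a six-membered oxapalladacycle (Pd, C7a, C3a, C3, C2, O1) of the Z-enolate, that is by intramolecular enolate O-arylation, and the aromatic furan makes it irreversible. No stereocentre is kept, since C3 of 9 forms racemic and is flattened on enolisation, which is intended because both centres are set in step 7. The step needs carbon before oxygen and iodide before bromide (secured by the iodide/bromide reactivity gap and the soft carbon terminus of the enolate), one regiochemistry on ring A (secured because the two bromines of 8 are homotopic), and survival of the third halogen (secured because ring closure is intramolecular, further coupling of 10 would be intermolecular at a bromide shielded by ring D, and ketone 4 is the limiting partner).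

Step 6
Reactants: 10 6-(benzyloxy)-2-[4-(benzyloxy)phenyl]-3-[3,5-bis(benzyloxy)phenyl]-4-bromo-1-benzofuran; 11 4-(benzyloxy)styrene (1-(benzyloxy)-4-ethenylbenzene)
Product: 13 6-(benzyloxy)-2-[4-(benzyloxy)phenyl]-4-{2-[4-(benzyloxy)phenyl]ethyl}-3-[3,5-bis(benzyloxy)phenyl]-1-benzofuran, via B-alkyl-9-BBN borane 12 (not isolated)
Conditions: 11, 9-BBN dimer, THF, 0 °C to rt; then 10, Pd(OAc)2 (5 mol %), SPhos (2-dicyclohexylphosphino-2',6'-dimethoxybiphenyl, 10 mol %), aq. K3PO4, THF, 65 °C
Reagents that add atoms: 9-borabicyclo[3.3.1]nonane, B1C2CCCC1CCC2 (its atoms stand only in 12)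
Why: Hydroboration followed by B-alkyl Suzuki–Miyaura coupling, in which 9-BBN adds boron to the terminal carbon of styrene 11 and the primary alkylborane passes its sp3 carbon to the arylpalladium bromide from 10, a bulky electron-rich biarylphosphine being used because the C4 bromide lies beside ring D.

Step 7
Reactants: 13 6-(benzyloxy)-2-[4-(benzyloxy)phenyl]-4-{2-[4-(benzyloxy)phenyl]ethyl}-3-[3,5-bis(benzyloxy)phenyl]-1-benzofuran
Product: 14 (2S,3R)-6-(benzyloxy)-2-[4-(benzyloxy)phenyl]-4-{2-[4-(benzyloxy)phenyl]ethyl}-3-[3,5-bis(benzyloxy)phenyl]-2,3-dihydro-1-benzofuran (2,3-cis)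
Conditions: [Ru(cod)(2-methylallyl)2] (10 mol %), SINpEt·HBF4 (1,3-bis[1-(naphthalen-1-yl)ethyl]-4,5-dihydroimidazolium tetrafluoroborate, 20 mol %, enantiomer selected to give 14), KOtBu (30 mol %), n-hexane, 70 °C; then 13, toluene, H2 (100 bar), 60 °C
Reagents that add atoms: none
Why: Proposed new method: the ruthenium bis(NHC) hydride formed in the flask should bind C2=C3 of ring B, the least aromatic and most electron-rich π bond of 13, and pass both hydrogens from the metal to one face (migratory insertion, then hydrogenolysis of the Ru–C bond with retention), so the 2,3-cis relationship follows from the mechanism, while the C2-symmetric naphthylethyl pocket, which must tell the O1/ring C edge from the C4/ring D edge, selects the face and hence (2S,3R), and the neutral to slightly basic medium protects the acid-labile C2–O1 bond of the cis product; the closest known reaction type is the asymmetric hydrogenation of 2-aryl- and 3-substituted benzofurans with this catalyst family, which has not been shown on fully substituted 2,3-diaryl furan double bonds, hence the raised pressure, temperature and loading.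

Step 8
Reactants: 14 (2S,3R)-pentabenzyl ether
Product: 15 5-[(2S,3R)-6-hydroxy-2-(4-hydroxyphenyl)-4-[2-(4-hydroxyphenyl)ethyl]-2,3-dihydro-1-benzofuran-3-yl]benzene-1,3-diol (target)
Conditions: H2 (1 atm), Pd/C (10 wt %), EtOAc/EtOH, rt, stopped after uptake of five equivalents
Reagents that add atoms: none
Why: Catalytic hydrogenolysis of aryl benzyl ethers, in which the five primary, unhindered O–CH2Ph bonds should be cleaved on palladium much faster than the secondary, doubly flanked C2–O1 bond of ring B, and the neutral medium at room temperature leaves both stereocentres untouched.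

**Compound list**
1 | 5-bromoresorcinol | Oc1cc(O)cc(Br)c1 | starting material
2 | 1,3-bis(benzyloxy)-5-bromobenzene | Brc1cc(OCc2ccccc2)cc(OCc2ccccc2)c1 | intermediate
3 | 4'-(benzyloxy)acetophenone | CC(=O)c1ccc(OCc2ccccc2)cc1 | starting material
4 | 1-[4-(benzyloxy)phenyl]-2-[3,5-bis(benzyloxy)phenyl]ethan-1-one | O=C(Cc1cc(OCc2ccccc2)cc(OCc2ccccc2)c1)c1ccc(OCc2ccccc2)cc1 | intermediate
5 | 4-(benzyloxy)aniline | Nc1ccc(OCc2ccccc2)cc1 | starting material
6 | 4-(benzyloxy)-2,6-dibromoaniline | Nc1c(Br)cc(OCc2ccccc2)cc1Br | intermediate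
7 | 4-(benzyloxy)-2,6-dibromobenzenediazonium p-toluenesulfonate (not isolated) | N#[N+]c1c(Br)cc(OCc2ccccc2)cc1Br.Cc1ccc(S(=O)(=O)[O-])cc1 | intermediate
8 | 5-(benzyloxy)-1,3-dibromo-2-iodobenzene | Ic1c(Br)cc(OCc2ccccc2)cc1Br | intermediate
9 | 2-[4-(benzyloxy)-2,6-dibromophenyl]-1-[4-(benzyloxy)phenyl]-2-[3,5-bis(benzyloxy)phenyl]ethan-1-one, racemic (not isolated) | O=C(c1ccc(OCc2ccccc2)cc1)C(c1cc(OCc2ccccc2)cc(OCc2ccccc2)c1)c1c(Br)cc(OCc2ccccc2)cc1Br | intermediate
10 | 6-(benzyloxy)-2-[4-(benzyloxy)phenyl]-3-[3,5-bis(benzyloxy)phenyl]-4-bromo-1-benzofuran | Brc1cc(OCc2ccccc2)cc2oc(-c3ccc(OCc4ccccc4)cc3)c(-c3cc(OCc4ccccc4)cc(OCc4ccccc4)c3)c12 | intermediate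
11 | 4-(benzyloxy)styrene | C=Cc1ccc(OCc2ccccc2)cc1 | starting material
12 | 9-{2-[4-(benzyloxy)phenyl]ethyl}-9-borabicyclo[3.3.1]nonane (not isolated) | C(Cc1ccc(OCc2ccccc2)cc1)B1C2CCCC1CCC2 | intermediate
13 | 6-(benzyloxy)-2-[4-(benzyloxy)phenyl]-4-{2-[4-(benzyloxy)phenyl]ethyl}-3-[3,5-bis(benzyloxy)phenyl]-1-benzofuran | c1ccccc1COc1ccc(CCc2cc(OCc3ccccc3)cc3oc(-c4ccc(OCc5ccccc5)cc4)c(-c4cc(OCc5ccccc5)cc(OCc5ccccc5)c4)c23)cc1 | intermediate
14 | (2S,3R)-6-(benzyloxy)-2-[4-(benzyloxy)phenyl]-4-{2-[4-(benzyloxy)phenyl]ethyl}-3-[3,5-bis(benzyloxy)phenyl]-2,3-dihydro-1-benzofuran (cis) | c1ccccc1COc1ccc(CCc2cc(OCc3ccccc3)cc3c2[C@@H](c2cc(OCc4ccccc4)cc(OCc4ccccc4)c2)[C@@H](c2ccc(OCc4ccccc4)cc2)O3)cc1 | intermediate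
15 | 5-[(2S,3R)-6-hydroxy-2-(4-hydroxyphenyl)-4-[2-(4-hydroxyphenyl)ethyl]-2,3-dihydro-1-benzofuran-3-yl]benzene-1,3-diol | Oc1ccc(CCc2cc(O)cc3c2[C@@H](c2cc(O)cc(O)c2)[C@@H](c2ccc(O)cc2)O3)cc1 | target

Total step count: 8. Longest linear sequence: 6 (steps 3, 4, 5, 6, 7, 8 from 5; equally steps 1, 2, 5, 6, 7, 8 from 1).

**Steps most likely to fail**

Step 7 (labelled step). The fully substituted C2=C3 bond is shielded by the twisted rings C and D and by the C4 chain. It may not reach the metal, so there is no turnover, or the two faces may be told apart poorly. The fallback sets out from 13 and comes back at 15, using only known chemistry. Hydrogenolysis of 13 (H2, 1 atm, Pd/C, THF/MeOH) first gives the pentaphenol benzofuran F1. Heterogeneous hydrogenation of this compound under forcing conditions (H2, 50 to 100 bar, Pd/C, EtOH, 60 to 80 °C) adds hydrogen syn from the metal surface. It should give the racemic cis compound, that is 15 together with its (2R,3S) mirror image F2. The two are separated by preparative HPLC on an amylose tris(3,5-dimethylphenylcarbamate) phase. The absolute configuration is assigned by electronic circular dichroism.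

Step 5. The first reductive elimination must join a hindered enolate carbon to an arylpalladium flanked by two bromines. It may stall, so that protodeiodination takes over, or the remaining bromide may couple further. The fallback sets out from 4 and 8, reverses the polarity of ring A, and comes back at 10. Riley oxidation of 4 (SeO2, dioxane/H2O, reflux) gives the unsymmetrical benzil F3. Iodine–magnesium exchange on 8 (iPrMgCl·LiCl, THF, −40 °C, kept cold to prevent collapse to the aryne) gives 4-(benzyloxy)-2,6-dibromophenylmagnesium chloride F4. This reagent adds to the more electrophilic carbonyl of F3, the one on ring D, because the other carbonyl is deactivated by the para benzyloxy group. The product is the tertiary ketol F5. SmI2 (THF/MeOH) removes the α-hydroxyl group and gives 9, now isolated. An Ullmann-type enolate O-arylation (CuI, 1,10-phenanthroline, Cs2CO3, DMF, 100 °C) then closes ring B to 10.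

Step 8. Hydrogenolytic opening of ring B at the benzylic C2–O1 bond may compete with debenzylation. Epimerisation at C2 through reversible ionisation on an acidic catalyst batch is a second risk. The fallback sets out from 13 and comes back at 15. It moves the debenzylation to the stage where ring B is still aromatic and has no benzylic C–O bond. Treating 13 with H2 (1 atm) and Pd/C gives the pentaphenol benzofuran F6. TBSCl and imidazole in DMF convert it into the penta(tert-butyldimethylsilyl) ether F7. Hydrogenation as in step 7 gives the (2S,3R)-cis pentasilyl ether F8. Et3N·3HF in THF at rt then frees 15 without hydrogen, strong acid or strong base.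

**Further compounds**
F1 | step 7 | 5-{6-hydroxy-2-(4-hydroxyphenyl)-4-[2-(4-hydroxyphenyl)ethyl]-1-benzofuran-3-yl}benzene-1,3-diol | Oc1ccc(CCc2cc(O)cc3oc(-c4ccc(O)cc4)c(-c4cc(O)cc(O)c4)c23)cc1
F2 | step 7 | 5-[(2R,3S)-6-hydroxy-2-(4-hydroxyphenyl)-4-[2-(4-hydroxyphenyl)ethyl]-2,3-dihydro-1-benzofuran-3-yl]benzene-1,3-diol (mirror image of 15) | Oc1ccc(CCc2cc(O)cc3c2[C@H](c2cc(O)cc(O)c2)[C@H](c2ccc(O)cc2)O3)cc1
F3 | step 5 | 1-[4-(benzyloxy)phenyl]-2-[3,5-bis(benzyloxy)phenyl]ethane-1,2-dione | O=C(C(=O)c1cc(OCc2ccccc2)cc(OCc2ccccc2)c1)c1ccc(OCc2ccccc2)cc1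
F4 | step 5 | 4-(benzyloxy)-2,6-dibromophenylmagnesium chloride | Cl[Mg]c1c(Br)cc(OCc2ccccc2)cc1Br
F5 | step 5 | 2-[4-(benzyloxy)-2,6-dibromophenyl]-1-[4-(benzyloxy)phenyl]-2-[3,5-bis(benzyloxy)phenyl]-2-hydroxyethan-1-one, racemic | O=C(c1ccc(OCc2ccccc2)cc1)C(O)(c1cc(OCc2ccccc2)cc(OCc2ccccc2)c1)c1c(Br)cc(OCc2ccccc2)cc1Br
F6 | step 8 | 5-{6-hydroxy-2-(4-hydroxyphenyl)-4-[2-(4-hydroxyphenyl)ethyl]-1-benzofuran-3-yl}benzene-1,3-diol | Oc1ccc(CCc2cc(O)cc3oc(-c4ccc(O)cc4)c(-c4cc(O)cc(O)c4)c23)cc1
F7 | step 8 | penta-O-(tert-butyldimethylsilyl) ether of the pentaphenol benzofuran | CC(C)(C)[Si](C)(C)Oc1ccc(CCc2cc(O[Si](C)(C)C(C)(C)C)cc3oc(-c4ccc(O[Si](C)(C)C(C)(C)C)cc4)c(-c4cc(O[Si](C)(C)C(C)(C)C)cc(O[Si](C)(C)C(C)(C)C)c4)c23)cc1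
F8 | step 8 | (2S,3R)-cis penta-O-(tert-butyldimethylsilyl) ether of 15 | CC(C)(C)[Si](C)(C)Oc1ccc(CCc2cc(O[Si](C)(C)C(C)(C)C)cc3c2[C@@H](c2cc(O[Si](C)(C)C(C)(C)C)cc(O[Si](C)(C)C(C)(C)C)c2)[C@@H](c2ccc(O[Si](C)(C)C(C)(C)C)cc2)O3)cc1
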